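Ring C is cut across O1–C2 and C3–C4. The O1–C8a=C4a–C4 unit of ring A is a latent ortho-quinone methide (phenol O1 ortho to the C4 carbon), and C2=C3 is a latent (E)-enol acetate of an electron-rich styrene, whose 4-oxyphenyl group on C2 fixes the regiochemistry. One chiral Brønsted acid-catalysed three-component oxa-[4+2] cycloaddition of salicylaldehyde 10, trimethyl orthoformate and enol acetate 14 therefore closes ring C and sets the trans C2/C3 pair; C4 emerges as a methyl ether that DDQ later turns into the ketone. The 1,1-diarylethane centre on ring A is set beforehand by hydroxyl-directed asymmetric hydrogenation.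

Key step: step 9

Assumption: 17 and 18 are carried as mixtures of C4 epimers, since C4 becomes the carbonyl carbon in step 11; the antipodes of the ligand (step 3) and of the chiral acid (step 9) that give the drawn configurations are fixed in a pilot run.

Step 1
Reactants: 1 1-(2,4-dihydroxy-6-methoxyphenyl)ethan-1-one
Product: 2 1-[2-hydroxy-6-methoxy-4-(methoxymethoxy)phenyl]ethan-1-one
Conditions: MOMCl (1.1 equiv), iPr2NEt, CH2Cl2, 0 °C
Reagents that add atoms: chloromethyl methyl ether COCCl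
Why: Selective O-alkylation (Williamson-type acetal formation) of the 4-hydroxyl, because the 2-hydroxyl is held in a hydrogen bond to the ketone and reacts far more slowly.

Step 2
Reactants: 2 1-[2-hydroxy-6-methoxy-4-(methoxymethoxy)phenyl]ethan-1-one; 3 [4-(benzyloxy)phenyl]magnesium bromide
Product: 5 2-{1-[4-(benzyloxy)phenyl]ethenyl}-3-methoxy-5-(methoxymethoxy)phenol, via tertiary carbinol 4 (not isolated)
Conditions: 3 (2.5 equiv), LaCl3·2LiCl (1 equiv), THF, 0 °C to rt; aq NH4Cl; then PPTS (5 mol %), toluene, 40 °C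
Reagents that add atoms: none
Why: Lanthanum-assisted Grignard 1,2-addition suppresses enolisation of the hindered chelated ketone and gives carbinol 4, whose ortho-hydroxy-stabilised tertiary benzylic cation loses a proton under mild acid (E1 dehydration) to the only possible alkene.

Step 3
Reactants: 5 2-{1-[4-(benzyloxy)phenyl]ethenyl}-3-methoxy-5-(methoxymethoxy)phenol
Product: 6 2-{(1R)-1-[4-(benzyloxy)phenyl]ethyl}-3-methoxy-5-(methoxymethoxy)phenol
Conditions: H2 (10 bar), [Rh(nbd)2]BF4 (2 mol %), Josiphos ligand 1-[2-(diphenylphosphino)ferrocenyl]ethyldi-tert-butylphosphine (2.2 mol %, of the handedness that delivers 6), MeOH, rt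
Reagents that add atoms: none
Why: Hydroxyl-directed rhodium-catalysed asymmetric hydrogenation of a 2-(1-arylvinyl)phenol, in which the phenol binds the cationic rhodium–diphosphine complex so that hydrogen is delivered to one enantioface of the 1,1-diarylethene and the (R) centre is set by the ligand.

Step 4
Reactants: 6 2-{(1R)-1-[4-(benzyloxy)phenyl]ethyl}-3-methoxy-5-(methoxymethoxy)phenol
Product: 8 3-{(1R)-1-[4-(benzyloxy)phenyl]ethyl}-2-hydroxy-4-methoxy-6-(methoxymethoxy)benzaldehyde, via hydroxymethylphenol 7 (not isolated)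
Conditions: MgCl2, Et3N, (CH2O)n, MeCN, reflux; aq HCl work-up
Reagents that add atoms: paraformaldehyde (as formaldehyde) C=O
Why: Casnati–Skattebøl ortho-formylation, in which the magnesium phenoxide directs hydroxymethylation to the single free ortho position and a second formaldehyde oxidises the benzylic alkoxide by hydride transfer.

Step 5
Reactants: 8 3-{(1R)-1-[4-(benzyloxy)phenyl]ethyl}-2-hydroxy-4-methoxy-6-(methoxymethoxy)benzaldehyde
Product: 9 2-(benzyloxy)-3-{(1R)-1-[4-(benzyloxy)phenyl]ethyl}-4-methoxy-6-(methoxymethoxy)benzaldehyde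
Conditions: BnBr, Cs2CO3, DMF, 50 °C
Reagents that add atoms: benzyl bromide BrCc1ccccc1
Why: Williamson etherification of the caesium phenoxide, which protects the oxygen that becomes O5 so that only the future O1 can later close ring C.

Step 6
Reactants: 9 2-(benzyloxy)-3-{(1R)-1-[4-(benzyloxy)phenyl]ethyl}-4-methoxy-6-(methoxymethoxy)benzaldehyde
Product: 10 2-(benzyloxy)-3-{(1R)-1-[4-(benzyloxy)phenyl]ethyl}-6-hydroxy-4-methoxybenzaldehyde
Conditions: 2 M HCl, THF, 50 °C
Reagents that add atoms: none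
Why: Acid hydrolysis of the methoxymethyl acetal, helped by the ortho formyl group, frees the future O1 while the benzyl ethers, the methyl ether and the diarylmethine centre are inert.

Step 7
Reactants: 11 1-(benzyloxy)-4-ethynylbenzene
Product: 13 potassium trifluoro{(E)-2-[4-(benzyloxy)phenyl]ethenyl}borate, via pinacol boronate 12 (not isolated)
Conditions: HBpin (1.1 equiv), Cp2Zr(H)Cl (5 mol %), Et3N (10 mol %), 60 °C; then KHF2 (aq), MeOH, rt
Reagents that add atoms: pinacolborane CC1(C)OBOC1(C)C; potassium hydrogen difluoride [K+].[F-].F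
Why: Zirconium-catalysed syn hydroboration of the terminal alkyne gives the anti-Markovnikov (E)-alkenylboronate, which KHF2 converts with retention into the crystalline trifluoroborate.

Step 8
Reactants: 13 potassium trifluoro{(E)-2-[4-(benzyloxy)phenyl]ethenyl}borate
Product: 14 (E)-2-[4-(benzyloxy)phenyl]ethenyl acetate
Conditions: AcOH (2 equiv), CuBr (10 mol %), DMAP (20 mol %), 4 Å MS, O2 (1 atm), MeCN, 60 °C
Reagents that add atoms: acetic acid CC(=O)O
Why: Chan–Lam-type oxidative C–O coupling of an alkenyltrifluoroborate with a carboxylic acid, in which transmetalation to copper and C–O reductive elimination retain the (E) geometry.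

Step 9
Reactants: 10 2-(benzyloxy)-3-{(1R)-1-[4-(benzyloxy)phenyl]ethyl}-6-hydroxy-4-methoxybenzaldehyde; 14 (E)-2-[4-(benzyloxy)phenyl]ethenyl acetate
Product: 17 (2R,3S)-5-(benzyloxy)-2-[4-(benzyloxy)phenyl]-6-{(1R)-1-[4-(benzyloxy)phenyl]ethyl}-4,7-dimethoxy-3,4-dihydro-2H-1-benzopyran-3-yl acetate as C4 epimers, via dimethyl acetal 15 (not isolated), via methoxy-ortho-quinone methide 16 (not isolated)
Conditions: HC(OMe)3 (1.5 equiv), 14 (2 equiv), 3,3'-bis(2,4,6-triisopropylphenyl)-1,1'-binaphthyl-2,2'-diyl N-triflylphosphoramide (10 mol %, enantiomer chosen for the required face), 5 Å MS, CH2Cl2, −20 °C to rt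
Reagents that add atoms: trimethyl orthoformate COC(OC)OC
Why: Acid-catalysed acetalisation of 10 gives 15, which loses methanol to the methoxy-ortho-quinone methide 16 held in a hydrogen-bonded ion pair by the chiral phosphoramide, and 16 (heterodiene O1=C8a–C4a=C4) undergoes an asynchronous inverse-electron-demand oxa-Diels–Alder reaction with 14 in which C4 bonds to the acetoxy-bearing C3 and O1 to the benzylic C2. The closest known reactions are the acid-catalysed three-component chroman synthesis from salicylaldehydes, orthoformate and styrenes and the chiral Brønsted acid-catalysed [4+2] cycloadditions of in situ ortho-quinone methides with styrenes; the intermolecular asymmetric use with an enol acetate applies these to a new substrate pair. Ring C closes as a six-membered ring in the [4+2] mode, with C–C bond formation leading and 6-endo capture of the developing C2 benzylic cation by O1 following. The trans C2/C3 relation follows from suprafacial addition to the (E)-alkene (and from acetoxy participation should the closure be stepwise), the absolute configuration (2R,3S) is to be set by the chiral counter-anion shielding one face of 16, and C4 forms as epimers that are erased in step 11. The step needs regioselectivity (the 4-benzyloxyphenyl group stabilises positive charge at C2 far better than the acetoxy group does at C3), selectivity for O1 over O5 (O5 is benzylated) and suppression of self-condensation of 16 (excess 14, dilution, low temperature).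

Step 10
Reactants: 17 (2R,3S)-5-(benzyloxy)-2-[4-(benzyloxy)phenyl]-6-{(1R)-1-[4-(benzyloxy)phenyl]ethyl}-4,7-dimethoxy-3,4-dihydro-2H-1-benzopyran-3-yl acetate
Product: 18 (2R,3S)-5-(benzyloxy)-2-[4-(benzyloxy)phenyl]-6-{(1R)-1-[4-(benzyloxy)phenyl]ethyl}-4,7-dimethoxy-3,4-dihydro-2H-1-benzopyran-3-ol as C4 epimers
Conditions: K2CO3 (0.2 equiv), MeOH–THF, 0 °C to rt
Reagents that add atoms: none
Why: Base-catalysed transesterification removes the acetate at the flavan stage, where no carbonyl is present and neither C2 nor C3 can epimerise.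

Step 11
Reactants: 18 (2R,3S)-5-(benzyloxy)-2-[4-(benzyloxy)phenyl]-6-{(1R)-1-[4-(benzyloxy)phenyl]ethyl}-4,7-dimethoxy-3,4-dihydro-2H-1-benzopyran-3-ol
Product: 19 (2R,3R)-5-(benzyloxy)-2-[4-(benzyloxy)phenyl]-6-{(1R)-1-[4-(benzyloxy)phenyl]ethyl}-3-hydroxy-7-methoxy-2,3-dihydro-4H-1-benzopyran-4-one
Conditions: DDQ (1.5 equiv), CH2Cl2–pH 7 buffer (10:1), 0 °C to rt
Reagents that add atoms: water O
Why: DDQ abstracts hydride from the α-methoxy benzylic C4–H next to the 5,7-dioxygenated ring A (as in oxidative cleavage of electron-rich benzylic ethers and C4 functionalisation of flavan-3-ols), water adds to the oxocarbenium ion and the hemiketal loses methanol to give the C4 ketone from both C4 epimers, with C2 and C3 untouched (the C3 descriptor changes from S to R only through the priority rules).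

Step 12
Reactants: 19 (2R,3R)-5-(benzyloxy)-2-[4-(benzyloxy)phenyl]-6-{(1R)-1-[4-(benzyloxy)phenyl]ethyl}-3-hydroxy-7-methoxy-2,3-dihydro-4H-1-benzopyran-4-one
Product: 20 (2R,3R)-3,5-dihydroxy-2-(4-hydroxyphenyl)-6-[(1R)-1-(4-hydroxyphenyl)ethyl]-7-methoxy-2,3-dihydro-4H-1-benzopyran-4-one
Conditions: H2 (1 atm), Pd(OH)2/C, EtOAc–MeOH, rt
Reagents that add atoms: none
Why: Neutral hydrogenolysis cleaves the three aryl benzyl ethers, while the aryl ketone (chelated by the freed 5-hydroxyl), the C2–O1 bond and the three stereocentres should survive a short exposure.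

Compound list
1 | 1-(2,4-dihydroxy-6-methoxyphenyl)ethan-1-one (commercial) | CC(=O)c1c(O)cc(O)cc1OC | starting material
2 | 1-[2-hydroxy-6-methoxy-4-(methoxymethoxy)phenyl]ethan-1-one | CC(=O)c1c(O)cc(OCOC)cc1OC | intermediate
3 | [4-(benzyloxy)phenyl]magnesium bromide (commercial THF solution) | Br[Mg]c1ccc(OCc2ccccc2)cc1 | starting material
4 | 2-{1-[4-(benzyloxy)phenyl]-1-hydroxyethyl}-3-methoxy-5-(methoxymethoxy)phenol (racemic tertiary carbinol, not isolated) | CC(O)(c1ccc(OCc2ccccc2)cc1)c1c(O)cc(OCOC)cc1OC | intermediate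
5 | 2-{1-[4-(benzyloxy)phenyl]ethenyl}-3-methoxy-5-(methoxymethoxy)phenol | C=C(c1ccc(OCc2ccccc2)cc1)c1c(O)cc(OCOC)cc1OC | intermediate
6 | 2-{(1R)-1-[4-(benzyloxy)phenyl]ethyl}-3-methoxy-5-(methoxymethoxy)phenol | C[C@H](c1ccc(OCc2ccccc2)cc1)c1c(O)cc(OCOC)cc1OC | intermediate
7 | 2-{(1R)-1-[4-(benzyloxy)phenyl]ethyl}-6-(hydroxymethyl)-3-methoxy-5-(methoxymethoxy)phenol (not isolated) | C[C@H](c1ccc(OCc2ccccc2)cc1)c1c(O)c(CO)c(OCOC)cc1OC | intermediate
8 | 3-{(1R)-1-[4-(benzyloxy)phenyl]ethyl}-2-hydroxy-4-methoxy-6-(methoxymethoxy)benzaldehyde | C[C@H](c1ccc(OCc2ccccc2)cc1)c1c(O)c(C=O)c(OCOC)cc1OC | intermediate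
9 | 2-(benzyloxy)-3-{(1R)-1-[4-(benzyloxy)phenyl]ethyl}-4-methoxy-6-(methoxymethoxy)benzaldehyde | C[C@H](c1ccc(OCc2ccccc2)cc1)c1c(OCc2ccccc2)c(C=O)c(OCOC)cc1OC | intermediate
10 | 2-(benzyloxy)-3-{(1R)-1-[4-(benzyloxy)phenyl]ethyl}-6-hydroxy-4-methoxybenzaldehyde | C[C@H](c1ccc(OCc2ccccc2)cc1)c1c(OCc2ccccc2)c(C=O)c(O)cc1OC | intermediate
11 | 1-(benzyloxy)-4-ethynylbenzene (commercial) | C#Cc1ccc(OCc2ccccc2)cc1 | starting material
12 | 2-{(E)-2-[4-(benzyloxy)phenyl]ethenyl}-4,4,5,5-tetramethyl-1,3,2-dioxaborolane (not isolated) | CC1(C)OB(/C=C/c2ccc(OCc3ccccc3)cc2)OC1(C)C | intermediate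
13 | potassium trifluoro{(E)-2-[4-(benzyloxy)phenyl]ethenyl}borate | [K+].F[B-](F)(F)/C=C/c1ccc(OCc2ccccc2)cc1 | intermediate
14 | (E)-2-[4-(benzyloxy)phenyl]ethenyl acetate | CC(=O)O/C=C/c1ccc(OCc2ccccc2)cc1 | intermediate
15 | 3-(benzyloxy)-4-{(1R)-1-[4-(benzyloxy)phenyl]ethyl}-2-(dimethoxymethyl)-5-methoxyphenol (dimethyl acetal of 10, not isolated) | C[C@H](c1ccc(OCc2ccccc2)cc1)c1c(OCc2ccccc2)c(C(OC)OC)c(O)cc1OC | intermediate
16 | 5-(benzyloxy)-4-{(1R)-1-[4-(benzyloxy)phenyl]ethyl}-3-methoxy-6-(methoxymethylidene)cyclohexa-2,4-dien-1-one (ortho-quinone methide, not isolated) | COC=C1C(=O)C=C(OC)C([C@H](C)c2ccc(OCc3ccccc3)cc2)=C1OCc1ccccc1 | intermediate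
17 | (2R,3S)-5-(benzyloxy)-2-[4-(benzyloxy)phenyl]-6-{(1R)-1-[4-(benzyloxy)phenyl]ethyl}-4,7-dimethoxy-3,4-dihydro-2H-1-benzopyran-3-yl acetate (2,3-trans; C4 epimers) | COc1cc2c(c(OCc3ccccc3)c1[C@H](C)c1ccc(OCc3ccccc3)cc1)C(OC)[C@H](OC(C)=O)[C@@H](c1ccc(OCc3ccccc3)cc1)O2 | intermediate
18 | (2R,3S)-5-(benzyloxy)-2-[4-(benzyloxy)phenyl]-6-{(1R)-1-[4-(benzyloxy)phenyl]ethyl}-4,7-dimethoxy-3,4-dihydro-2H-1-benzopyran-3-ol (2,3-trans; C4 epimers) | COc1cc2c(c(OCc3ccccc3)c1[C@H](C)c1ccc(OCc3ccccc3)cc1)C(OC)[C@H](O)[C@@H](c1ccc(OCc3ccccc3)cc1)O2 | intermediate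
19 | (2R,3R)-5-(benzyloxy)-2-[4-(benzyloxy)phenyl]-6-{(1R)-1-[4-(benzyloxy)phenyl]ethyl}-3-hydroxy-7-methoxy-2,3-dihydro-4H-1-benzopyran-4-one | COc1cc2c(c(OCc3ccccc3)c1[C@H](C)c1ccc(OCc3ccccc3)cc1)C(=O)[C@H](O)[C@@H](c1ccc(OCc3ccccc3)cc1)O2 | intermediate
20 | (2R,3R)-3,5-dihydroxy-2-(4-hydroxyphenyl)-6-[(1R)-1-(4-hydroxyphenyl)ethyl]-7-methoxy-2,3-dihydro-4H-1-benzopyran-4-one | COc1cc2c(c(O)c1[C@H](C)c1ccc(O)cc1)C(=O)[C@H](O)[C@@H](c1ccc(O)cc1)O2 | target

Total step count: 12. Longest linear sequence: 10 steps (steps 1–6 and 9–12); steps 7 and 8 make the dienophile in a side branch.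

Steps most likely to fail

1. Step 9 (key cycloaddition). The chiral acid may bind the heterodiene without discriminating the two faces of the dienophile, or may control only the C4 face so that the C4 epimers carry opposite ring-C series. The weakly nucleophilic enol acetate may also add too slowly, so that self-condensation of the ortho-quinone methide or Friedel–Crafts attack at C8 takes over. The acetoxy group may partly override the aryl group in directing the regiochemistry. Fallback, setting out from 10 and 14 and returning at 20: the same three-component reaction is run with the achiral Lewis acid Sc(OTf)3 (HC(OMe)3, CH2Cl2, rt), the established racemic protocol, and should give the 2,3-trans acetate as both ring-C antipodes F1. Methanolysis (K2CO3, MeOH) gives the flavan-3-ols F2, and DDQ oxidation as in step 11 gives the two diastereomeric hydroxy ketones F3. Acylation of the 3-hydroxyl with (S)-1-phenylethyl chloroformate (pyridine, DMAP, CH2Cl2) places a stereocentre next to ring C, so the two carbonates should separate on silica to give the (2R,3R) carbonate F4. Hydrogenolysis under the conditions of step 12 cleaves this benzylic carbonate together with the benzyl ethers and delivers 20.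

2. Step 11 (DDQ oxidation). Hydride abstraction may be slow when the 4-methoxy group sits pseudo-axial, because C4–H is then poorly aligned with ring A. It may also occur at the other activated benzylic C–H bonds (C2–H, the diarylmethine). Fallback, setting out from 18 and returning at 19: acid solvolysis of the 4-methoxy group (TsOH 0.2 equiv, THF–H2O 4:1, 40 °C, high dilution) gives the 3,4-diol F5, and chemoselective oxidation of its benzylic 4-hydroxyl with activated MnO2 (CH2Cl2, rt) gives 19.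

3. Step 3 (asymmetric hydrogenation). Enantioface discrimination may be low, or turnover slow, at the di-ortho-substituted, twisted 1,1-diarylethene. Fallback, setting out from 5 and returning at 6: hydrogenation with the achiral complex RhCl(PPh3)3 (H2, toluene–EtOH) gives the racemic phenol F6. Esterification with (1S)-camphanoyl chloride (Et3N, DMAP, CH2Cl2) and separation of the diastereomeric esters by crystallisation or chromatography gives the (R)-configured camphanate F7, and methanolysis (K2CO3, MeOH) returns 6.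

Further compounds
F1 | step 9 | 2,3-trans-5-(benzyloxy)-2-[4-(benzyloxy)phenyl]-6-{(1R)-1-[4-(benzyloxy)phenyl]ethyl}-4,7-dimethoxy-3,4-dihydro-2H-1-benzopyran-3-yl acetate (both ring-C antipodes; C4 epimers) | COc1cc2c(c(OCc3ccccc3)c1[C@H](C)c1ccc(OCc3ccccc3)cc1)C(OC)C(OC(C)=O)C(c1ccc(OCc3ccccc3)cc1)O2
F2 | step 9 | 2,3-trans-5-(benzyloxy)-2-[4-(benzyloxy)phenyl]-6-{(1R)-1-[4-(benzyloxy)phenyl]ethyl}-4,7-dimethoxy-3,4-dihydro-2H-1-benzopyran-3-ol (both ring-C antipodes; C4 epimers) | COc1cc2c(c(OCc3ccccc3)c1[C@H](C)c1ccc(OCc3ccccc3)cc1)C(OC)C(O)C(c1ccc(OCc3ccccc3)cc1)O2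
F3 | step 9 | 2,3-trans-5-(benzyloxy)-2-[4-(benzyloxy)phenyl]-6-{(1R)-1-[4-(benzyloxy)phenyl]ethyl}-3-hydroxy-7-methoxy-2,3-dihydro-4H-1-benzopyran-4-one (both ring-C antipodes) | COc1cc2c(c(OCc3ccccc3)c1[C@H](C)c1ccc(OCc3ccccc3)cc1)C(=O)C(O)C(c1ccc(OCc3ccccc3)cc1)O2
F4 | step 9 | (2R,3R)-5-(benzyloxy)-2-[4-(benzyloxy)phenyl]-6-{(1R)-1-[4-(benzyloxy)phenyl]ethyl}-7-methoxy-4-oxo-3,4-dihydro-2H-1-benzopyran-3-yl (1S)-1-phenylethyl carbonate | COc1cc2c(c(OCc3ccccc3)c1[C@H](C)c1ccc(OCc3ccccc3)cc1)C(=O)[C@H](OC(=O)O[C@@H](C)c1ccccc1)[C@@H](c1ccc(OCc3ccccc3)cc1)O2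
F5 | step 11 | (2R,3S)-5-(benzyloxy)-2-[4-(benzyloxy)phenyl]-6-{(1R)-1-[4-(benzyloxy)phenyl]ethyl}-7-methoxy-3,4-dihydro-2H-1-benzopyran-3,4-diol (C4 epimers) | COc1cc2c(c(OCc3ccccc3)c1[C@H](C)c1ccc(OCc3ccccc3)cc1)C(O)[C@H](O)[C@@H](c1ccc(OCc3ccccc3)cc1)O2
F6 | step 3 | racemic 2-{1-[4-(benzyloxy)phenyl]ethyl}-3-methoxy-5-(methoxymethoxy)phenol | CC(c1ccc(OCc2ccccc2)cc1)c1c(O)cc(OCOC)cc1OC
F7 | step 3 | 2-{(1R)-1-[4-(benzyloxy)phenyl]ethyl}-3-methoxy-5-(methoxymethoxy)phenyl (1S,4R)-4,7,7-trimethyl-3-oxo-2-oxabicyclo[2.2.1]heptane-1-carboxylate | O=C(Oc1cc(OCOC)cc(OC)c1[C@H](C)c1ccc(OCc2ccccc2)cc1)[C@@]12CC[C@@](C)(C(=O)O1)C2(C)C
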